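**Plan**
- Cuts, in retrosynthetic order: CO2H back to CH2OAc, then the O1–O2 bond of the 1,2-dioxolane. Next come the C3–CH2 bond of the side arm (allyl + methyl ketone) and the C4–C5 bond (methallyl + methyl ketone). Last are the acyl–CH3 bond and the aryl–CH2 bond of the chain.
- Enabling feature: in the ring O1–O2–C3–C4–C5 the O1–O2 bond is the only weak bond. C3 and C5 are fully substituted, so they have no α-H and cannot be oxidised to carbonyls. They stand 1,3 across C4, so both oxygens fit on one iodine(III) atom in a six-membered ring that can contract to the five-membered peroxide.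
- Forward order: the chain is joined first (B-alkyl Suzuki coupling, methyl ketone). The C4–C5 bond follows, then ozonolysis, the C3–arm bond, ozonolysis/reduction and acetate. The only ring closes in step 12, and the acid is made last.
- Stereochemistry: C5 comes from a 3,3′-Br2-BINOL-catalysed methallylboration. C3 comes from an (S)-catalyst-controlled allylboration of the silyl-protected β-oxy ketone.
- Because the two selections are independent, the minor enantiomer of the first addition ends up mainly in a separable diastereomer. The ring closure breaks no C–O bond.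

Key step: step 12

Assumption: the sense of induction in step 8 is taken from the aryl methyl ketone series, where the (R)-catalyst is taken to give, with methyl pointing back, OH → larger residue → allyl running clockwise. If a test reaction shows the opposite sense for dialkyl ketone 13, the catalyst of step 8 is exchanged for its antipode and nothing else changes. In step 4, whichever enantiomer gives the (S)-carbinol in a test reaction is meant.

**Route**

Step 1
Reactants: 1 methyl undec-10-enoate; 2 bromobenzene
Product: 4 methyl 11-phenylundecanoate, via alkylborane 3 (not isolated)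
Conditions: 9-BBN, THF, 0 °C → rt; then 2, PdCl2(dppf) (3 mol %), K2CO3, DMF–THF, 50 °C
Reagents that add atoms: none
Why: Anti-Markovnikov hydroboration of the terminal alkene with 9-BBN leaves the ester alone, and the primary alkylborane then enters a B-alkyl Suzuki–Miyaura coupling with the aryl bromide under a carbonate base that does not saponify the ester.

Step 2
Reactants: 4 methyl 11-phenylundecanoate
Product: 6 12-phenyldodecan-2-one, via Weinreb amide 5 (not isolated)
Conditions: MeNH(OMe)·HCl, i-PrMgCl, THF, −20 °C; then MeMgBr, 0 °C → rt; 1 M HCl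
Reagents that add atoms: methylmagnesium bromide, C[Mg]Br
Why: The magnesium amide converts the ester into the N-methoxy-N-methylamide, and its chelated adduct with MeMgBr survives until the quench, so the Weinreb ketone synthesis should stop at the methyl ketone.

Step 3
Reactants: 7 2-methylallylmagnesium chloride
Product: 9 5,5-dimethyl-2-(2-methylprop-2-en-1-yl)-1,3,2-dioxaborinane, via methallylboronic acid 8 (not isolated)
Conditions: B(OMe)3, THF–Et2O, −78 °C → rt; 1 M HCl; then 2,2-dimethylpropane-1,3-diol, MgSO4, pentane, rt
Reagents that add atoms: trimethyl borate, COB(OC)OC; 2,2-dimethylpropane-1,3-diol, CC(C)(CO)CO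
Why: Borylation of an allylic Grignard reagent followed by esterification with a 1,3-diol is the standard route to six-membered allylboronates, which exchange with a binaphthol catalyst whereas pinacol esters do not.

Step 4
Reactants: 6 12-phenyldodecan-2-one; 9 5,5-dimethyl-2-(2-methylprop-2-en-1-yl)-1,3,2-dioxaborinane
Product: 10 (4S)-2,4-dimethyl-14-phenyltetradec-1-en-4-ol
Conditions: 3,3′-Br2-BINOL (10 mol %) as the single enantiomer selected for (S)-10, t-BuOH (2 equiv), toluene, 0 °C → rt
Reagents that add atoms: none
Why: In this chiral-diol-catalysed asymmetric allylboration of a ketone, exchange of one boronate oxygen for the binaphthol gives a more Lewis acidic boronate that reacts through a closed Zimmerman–Traxler chair (methyl axial, chain equatorial), and the catalyst selects the face that makes the future C5 (S); unbranched alkyl methyl ketones lie within the known scope.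

Step 5
Reactants: 10 (4S)-2,4-dimethyl-14-phenyltetradec-1-en-4-ol
Product: 11 triethyl{[(4S)-2,4-dimethyl-14-phenyltetradec-1-en-4-yl]oxy}silane
Conditions: TESOTf, 2,6-lutidine, CH2Cl2, 0 °C
Reagents that add atoms: triethylsilyl trifluoromethanesulfonate, CC[Si](CC)(CC)OS(=O)(=O)C(F)(F)F
Why: Silyl triflate/lutidine silylation works on hindered tertiary alcohols, and the ether blocks retro-aldol cleavage of the coming β-oxy ketone and keeps the hydroxyl from binding the next boronate and delivering allyl outside catalyst control.

Step 6
Reactants: 11 triethyl{[(4S)-2,4-dimethyl-14-phenyltetradec-1-en-4-yl]oxy}silane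
Product: 13 (4S)-4-methyl-14-phenyl-4-[(triethylsilyl)oxy]tetradecan-2-one, via ozonide 12 (not isolated)
Conditions: O3, CH2Cl2, −78 °C (dye end point); then PPh3, −78 °C → rt
Reagents that add atoms: ozone, [O-][O+]=O
Why: Criegee ozonolysis takes the 1,1-disubstituted alkene far faster than the phenyl ring, and phosphine reduction of the ozonide should give the methyl ketone with the carbinol centre untouched.

Step 7
Reactants: 14 allylmagnesium bromide
Product: 16 5,5-dimethyl-2-(prop-2-en-1-yl)-1,3,2-dioxaborinane, via allylboronic acid 15 (not isolated)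
Conditions: B(OMe)3, Et2O, −78 °C → rt; 1 M HCl; then 2,2-dimethylpropane-1,3-diol, MgSO4, pentane, rt
Reagents that add atoms: trimethyl borate, COB(OC)OC; 2,2-dimethylpropane-1,3-diol, CC(C)(CO)CO
Why: This is the same Grignard borylation and diol esterification as in step 3.

Step 8
Reactants: 13 (4S)-4-methyl-14-phenyl-4-[(triethylsilyl)oxy]tetradecan-2-one; 16 5,5-dimethyl-2-(prop-2-en-1-yl)-1,3,2-dioxaborinane
Product: 17 (4S,6S)-4,6-dimethyl-16-phenyl-6-[(triethylsilyl)oxy]hexadec-1-en-4-ol
Conditions: (S)-3,3′-Br2-BINOL (10 mol %), t-BuOH (2 equiv), toluene, rt; chromatographic removal of the C4 epimer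
Reagents that add atoms: none
Why: The same catalytic asymmetric allylboration is applied with the (S)-catalyst to a ketone whose flanks differ strongly in size (methyl against a neopentyl-type CH2), so reagent control should set the future C3 anti to C5, and the minor diastereomer, which also collects most of the minor enantiomer from step 4, is removed.

Step 9
Reactants: 17 (4S,6S)-4,6-dimethyl-16-phenyl-6-[(triethylsilyl)oxy]hexadec-1-en-4-ol
Product: 19 (3S,5S)-3,5-dimethyl-15-phenyl-5-[(triethylsilyl)oxy]pentadecane-1,3-diol, via ozonide 18 (not isolated)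
Conditions: O3, CH2Cl2, −78 °C; then MeOH, NaBH4, −78 °C → rt
Reagents that add atoms: ozone, [O-][O+]=O
Why: Ozonolysis of the monosubstituted alkene and borohydride reduction of the ozonide shorten the allyl group to the 2-hydroxyethyl arm without touching either carbinol centre.

Step 10
Reactants: 19 (3S,5S)-3,5-dimethyl-15-phenyl-5-[(triethylsilyl)oxy]pentadecane-1,3-diol
Product: 20 (3S,5S)-3-hydroxy-3,5-dimethyl-15-phenyl-5-[(triethylsilyl)oxy]pentadecyl acetate
Conditions: Ac2O (1.2 equiv), pyridine, CH2Cl2, 0 °C → rt
Reagents that add atoms: acetic anhydride, CC(=O)OC(C)=O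
Why: Acylation with anhydride and pyridine, without DMAP, is selective for the primary hydroxyl over the tertiary one.

Step 11
Reactants: 20 (3S,5S)-3-hydroxy-3,5-dimethyl-15-phenyl-5-[(triethylsilyl)oxy]pentadecyl acetate
Product: 21 (3S,5S)-3,5-dihydroxy-3,5-dimethyl-15-phenylpentadecyl acetate
Conditions: HF·pyridine, pyridine, THF, 0 °C → rt
Reagents that add atoms: none
Why: Fluoride-driven Si–O cleavage under buffered conditions spares the acetate and is too mild to ionise the tertiary carbinols.

Step 12
Reactants: 21 (3S,5S)-3,5-dihydroxy-3,5-dimethyl-15-phenylpentadecyl acetate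
Product: 23 2-[(3S,5S)-3,5-dimethyl-5-(10-phenyldecyl)-1,2-dioxolan-3-yl]ethyl acetate, via dioxaiodinane 22 (not isolated)
Conditions: 1-(tert-butylsulfonyl)-2-iodosylbenzene (1.05 equiv), 4 Å MS, PhCl (0.01 M), rt, dark; filtration under Ar; then hν (405 nm LED), −40 °C
Reagents that add atoms: none
Why: Proposed new method: the monomeric, soluble iodosylarene should condense with both tertiary hydroxyls of 21 (the sieves take up the water and no acetate competes for iodine) to give the six-membered 1,3,2-dioxaiodinane 22, in which the diolate must occupy two cis sites, the sulfonyl oxygen fills the site trans to one I–O bond, and the two oxygens are held within about 3 Å. Light of 405 nm, absorbed by the iodane but not by a dialkyl peroxide, breaks one I–O bond, and the iodanyl radical left behind holds the second alkoxide only through a weak three-electron bond, so that it either sheds ArI to give a singlet 1,3-dioxyl pair or is attacked at oxygen by the first oxyl radical; both paths form O1–O2. The closest known reaction types are the light-driven generation of alkoxyl radicals from alcohols and iodine(III) reagents, which normally ends in β-scission or 1,5-hydrogen transfer, and the in-cage coupling of two tert-alkoxyl radicals from hyponitrites to dialkyl peroxides. The 1,2-dioxolane closes by radical–radical combination at oxygen, formally a ring contraction of the six-membered iodane to the five-membered peroxide with extrusion of the aryl iodide. No stereocentre is created and neither C–O bond is broken, so C3 and C5 carry the configurations set in steps 8 and 4 into the ring with retention. The selectivity needed is chemoselectivity for O–O coupling over β-scission and over 1,5-hydrogen transfer from the decyl chain and the neighbouring methyl and methylene groups; it is secured by the release of both oxygens from one iodine atom, by the geminal substitution at C3 and C5 that presses them together, by an arm kept at the acetate level so that only methyl or unstabilised primary radicals could be expelled, and by −40 °C in a solvent without weak C–H bonds, which slows the activated side reactions but not a barrierless coupling.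

Step 13
Reactants: 23 2-[(3S,5S)-3,5-dimethyl-5-(10-phenyldecyl)-1,2-dioxolan-3-yl]ethyl acetate
Product: 24 2-[(3S,5S)-3,5-dimethyl-5-(10-phenyldecyl)-1,2-dioxolan-3-yl]ethan-1-ol
Conditions: K2CO3 (cat.), MeOH, 0 °C → rt
Reagents that add atoms: none
Why: Base-catalysed transesterification removes the acetate, and because the peroxide carbons carry no hydrogen a Kornblum–DeLaMare fragmentation is impossible.

Step 14
Reactants: 24 2-[(3S,5S)-3,5-dimethyl-5-(10-phenyldecyl)-1,2-dioxolan-3-yl]ethan-1-ol
Product: 26 andavadoic acid, 2-[(3R,5S)-3,5-dimethyl-5-(10-phenyldecyl)-1,2-dioxolan-3-yl]acetic acid, via aldehyde 25 (not isolated)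
Conditions: TEMPO (20 mol %), PhI(OAc)2 (2.5 equiv), MeCN–H2O (1:1), rt
Reagents that add atoms: water, O
Why: Oxoammonium (TEMPO) oxidation through the aldehyde hydrate runs near neutral pH without metals or reductants, which dialkyl peroxides tolerate and which avoids base-induced β-elimination of the β-peroxy aldehyde; the C3 descriptor changes from S to R by priority only.

**Compound list**
1 | methyl undec-10-enoate | C=CCCCCCCCCC(=O)OC | starting material
2 | bromobenzene | Brc1ccccc1 | starting material
3 | methyl 11-(9-borabicyclo[3.3.1]nonan-9-yl)undecanoate | COC(=O)CCCCCCCCCCB1C2CCCC1CCC2 | intermediate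
4 | methyl 11-phenylundecanoate | COC(=O)CCCCCCCCCCc1ccccc1 | intermediate
5 | N-methoxy-N-methyl-11-phenylundecanamide | CON(C)C(=O)CCCCCCCCCCc1ccccc1 | intermediate
6 | 12-phenyldodecan-2-one | CC(=O)CCCCCCCCCCc1ccccc1 | intermediate
7 | 2-methylallylmagnesium chloride | CC(=C)C[Mg]Cl | starting material
8 | (2-methylprop-2-en-1-yl)boronic acid | CC(=C)CB(O)O | intermediate
9 | 5,5-dimethyl-2-(2-methylprop-2-en-1-yl)-1,3,2-dioxaborinane | CC(=C)CB1OCC(C)(C)CO1 | intermediate
10 | (4S)-2,4-dimethyl-14-phenyltetradec-1-en-4-ol | C[C@](O)(CCCCCCCCCCc1ccccc1)CC(C)=C | intermediate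
11 | triethyl{[(4S)-2,4-dimethyl-14-phenyltetradec-1-en-4-yl]oxy}silane | C[C@](O[Si](CC)(CC)CC)(CCCCCCCCCCc1ccccc1)CC(C)=C | intermediate
12 | secondary ozonide (3-methyl-1,2,4-trioxolan-3-yl) of 11, trioxolane carbon unassigned | C[C@](O[Si](CC)(CC)CC)(CCCCCCCCCCc1ccccc1)CC1(C)OCOO1 | intermediate
13 | (4S)-4-methyl-14-phenyl-4-[(triethylsilyl)oxy]tetradecan-2-one | C[C@](O[Si](CC)(CC)CC)(CCCCCCCCCCc1ccccc1)CC(C)=O | intermediate
14 | allylmagnesium bromide | C=CC[Mg]Br | starting material
15 | prop-2-en-1-ylboronic acid | C=CCB(O)O | intermediate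
16 | 5,5-dimethyl-2-(prop-2-en-1-yl)-1,3,2-dioxaborinane | C=CCB1OCC(C)(C)CO1 | intermediate
17 | (4S,6S)-4,6-dimethyl-16-phenyl-6-[(triethylsilyl)oxy]hexadec-1-en-4-ol | C[C@](O[Si](CC)(CC)CC)(CCCCCCCCCCc1ccccc1)C[C@](C)(CC=C)O | intermediate
18 | secondary ozonide (1,2,4-trioxolan-3-yl) of 17, trioxolane carbon unassigned | C[C@](O[Si](CC)(CC)CC)(CCCCCCCCCCc1ccccc1)C[C@](C)(CC1OCOO1)O | intermediate
19 | (3S,5S)-3,5-dimethyl-15-phenyl-5-[(triethylsilyl)oxy]pentadecane-1,3-diol | C[C@](O[Si](CC)(CC)CC)(CCCCCCCCCCc1ccccc1)C[C@](C)(CCO)O | intermediate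
20 | (3S,5S)-3-hydroxy-3,5-dimethyl-15-phenyl-5-[(triethylsilyl)oxy]pentadecyl acetate | C[C@](O[Si](CC)(CC)CC)(CCCCCCCCCCc1ccccc1)C[C@](C)(CCOC(C)=O)O | intermediate
21 | (3S,5S)-3,5-dihydroxy-3,5-dimethyl-15-phenylpentadecyl acetate | C[C@](O)(CCCCCCCCCCc1ccccc1)C[C@](C)(CCOC(C)=O)O | intermediate
22 | 2-{(4S,6S)-2-[2-(tert-butylsulfonyl)phenyl]-4,6-dimethyl-6-(10-phenyldecyl)-1,3,2λ3-dioxaiodinan-4-yl}ethyl acetate | C[C@]1(CCCCCCCCCCc2ccccc2)C[C@](C)(CCOC(C)=O)OI(c2ccccc2S(=O)(=O)C(C)(C)C)O1 | intermediate
23 | 2-[(3S,5S)-3,5-dimethyl-5-(10-phenyldecyl)-1,2-dioxolan-3-yl]ethyl acetate | C[C@]1(CCCCCCCCCCc2ccccc2)C[C@](C)(CCOC(C)=O)OO1 | intermediate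
24 | 2-[(3S,5S)-3,5-dimethyl-5-(10-phenyldecyl)-1,2-dioxolan-3-yl]ethan-1-ol | C[C@]1(CCCCCCCCCCc2ccccc2)C[C@](C)(CCO)OO1 | intermediate
25 | 2-[(3R,5S)-3,5-dimethyl-5-(10-phenyldecyl)-1,2-dioxolan-3-yl]acetaldehyde | C[C@]1(CCCCCCCCCCc2ccccc2)C[C@](C)(CC=O)OO1 | intermediate
26 | andavadoic acid, 2-[(3R,5S)-3,5-dimethyl-5-(10-phenyldecyl)-1,2-dioxolan-3-yl]acetic acid | C[C@]1(CCCCCCCCCCc2ccccc2)C[C@](C)(CC(=O)O)OO1 | target

**Step count**
Total step count: 14.
Longest linear sequence: 12 steps (1, 2, 4, 5, 6, 8, 9, 10, 11, 12, 13, 14). Steps 3 and 7 prepare the two boronates on the side.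

**Steps most likely to fail**

Step 12 (O–O closure).
- What may go wrong: the hindered di-tertiary diol may bind iodine through one oxygen only, or bridge two iodine atoms. The two oxyl centres may also be released one after the other, so that 1,5-hydrogen transfer and β-scission outrun the coupling.
- Fallback: both C–O bonds are made from hydrogen peroxide by known reactions, in place of the O–O bond. It sets out from ketone 13 and comes back at alcohol 24.
- Allylboration of 13 with 16 under the (R)-catalyst should give the C3-epimeric homoallylic alcohol F1. Ozonolysis with borohydride work-up then gives the epimeric diol F2.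
- Tosylation of the primary hydroxyl (TsCl, pyridine) gives the monotosylate F3. KOt-Bu closes it by a 4-exo-tet Williamson reaction to the 2,2-disubstituted oxetane F4, with the C3–O bond intact.
- Ethereal H2O2 with catalytic TMSOTf opens such oxetanes at the tertiary carbon with inversion and should also strip the silyl ether. This gives the hydroperoxy diol F5, which has the C3 arrangement of the target.
- Catalytic acid (Amberlyst 15, CH2Cl2) then ionises the C5 carbinol and the hydroperoxide captures the cation. This is the classical preparation of tetraalkyl-1,2-dioxolanes from di-tertiary 1,3-diols and hydrogen peroxide.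
- C5 is scrambled in this closure, so 24 has to be separated by chromatography from the C5-epimeric dioxolane alcohol F6. C3 remains fixed, so both are single enantiomers, and the route goes on with step 14.

Step 4 (first carbinol centre).
- What may go wrong: the catalyst may discriminate poorly between methyl and the unbranched chain, which means poor facial selectivity.
- Fallback: a one-carbon asymmetric addition followed by epoxide opening. It sets out from ketone 6 and comes back at carbinol 10.
- Catalytic asymmetric Corey–Chaykovsky epoxidation is a reaction known to single out methyl ketones. Conditions are dimethylsulfoxonium methylide, the lanthanum–lithium–binaphthoxide antipode that delivers the (S)-product, a triarylphosphine oxide additive, 5 Å MS, THF, rt. It should give the terminal epoxide (2S)-2-methyl-2-(10-phenyldecyl)oxirane F7.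
- Copper-catalysed opening at the CH2 terminus with isopropenylmagnesium bromide (CuI, THF, −30 °C) keeps the tertiary C–O bond and gives 10.

Step 8 (second carbinol centre).
- What may go wrong: addition to the hindered ketone may be slow, and catalyst control may be eroded by the resident centre or by uncatalysed background addition.
- Fallback: the centre is set by epoxidation of an alkene in place of addition to the ketone. It sets out from ketone 13 and comes back at diol 19.
- Horner–Wadsworth–Emmons olefination (triethyl phosphonoacetate, NaH, THF) with separation of the geometric isomers gives the (E)-enoate F8. DIBAL-H reduction then gives the (E)-allylic alcohol F9.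
- Sharpless epoxidation with D-(−)-diethyl tartrate (Ti(Oi-Pr)4, t-BuOOH, 4 Å MS, CH2Cl2, −20 °C) should give the (2R,3R)-epoxy alcohol F10, as for other E-3-methyl-2-alken-1-ols.
- Red-Al delivers hydride to C2 and leaves the tertiary C3–O bond, which gives 19.

**Further compounds**
F1 | step 12 | (4R,6S)-4,6-dimethyl-16-phenyl-6-[(triethylsilyl)oxy]hexadec-1-en-4-ol | C[C@](O[Si](CC)(CC)CC)(CCCCCCCCCCc1ccccc1)C[C@@](C)(CC=C)O
F2 | step 12 | (3R,5S)-3,5-dimethyl-15-phenyl-5-[(triethylsilyl)oxy]pentadecane-1,3-diol | C[C@](O[Si](CC)(CC)CC)(CCCCCCCCCCc1ccccc1)C[C@@](C)(CCO)O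
F3 | step 12 | (3R,5S)-3-hydroxy-3,5-dimethyl-15-phenyl-5-[(triethylsilyl)oxy]pentadecyl 4-methylbenzenesulfonate | C[C@](O[Si](CC)(CC)CC)(CCCCCCCCCCc1ccccc1)C[C@@](C)(CCOS(=O)(=O)c1ccc(C)cc1)O
F4 | step 12 | triethyl({(2S)-2-methyl-1-[(2R)-2-methyloxetan-2-yl]-12-phenyldodecan-2-yl}oxy)silane | C[C@](O[Si](CC)(CC)CC)(CCCCCCCCCCc1ccccc1)C[C@@]2(C)CCO2
F5 | step 12 | (3S,5S)-3-hydroperoxy-3,5-dimethyl-15-phenylpentadecane-1,5-diol | C[C@](O)(CCCCCCCCCCc1ccccc1)C[C@](C)(CCO)OO
F6 | step 12 | 2-[(3S,5R)-3,5-dimethyl-5-(10-phenyldecyl)-1,2-dioxolan-3-yl]ethan-1-ol | C[C@@]1(CCCCCCCCCCc2ccccc2)C[C@](C)(CCO)OO1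
F7 | step 4 | (2S)-2-methyl-2-(10-phenyldecyl)oxirane | C[C@]1(CCCCCCCCCCc2ccccc2)CO1
F8 | step 8 | ethyl (2E,5S)-3,5-dimethyl-15-phenyl-5-[(triethylsilyl)oxy]pentadec-2-enoate | C[C@](O[Si](CC)(CC)CC)(CCCCCCCCCCc1ccccc1)C/C(C)=C/C(=O)OCC
F9 | step 8 | (2E,5S)-3,5-dimethyl-15-phenyl-5-[(triethylsilyl)oxy]pentadec-2-en-1-ol | C[C@](O[Si](CC)(CC)CC)(CCCCCCCCCCc1ccccc1)C/C(C)=C/CO
F10 | step 8 | [(2R,3R)-3-methyl-3-{(2S)-2-methyl-12-phenyl-2-[(triethylsilyl)oxy]dodecyl}oxiran-2-yl]methanol | C[C@](O[Si](CC)(CC)CC)(CCCCCCCCCCc1ccccc1)C[C@@]2(C)O[C@@H]2CO
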